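A small charge of Xa, 0.170 M against 1.50 M of Xb, makes up the summer flask, and its yield at 10 h has to be read from the plateaus of the earlier runs.

| flask | Xa | Xb | time |
|---|---|---|---|
| dawn | 0.500 M | 0.750 M |  |
| autumn | 0.250 M | 0.500 M |  |
| winter | 0.500 M | 1.10 M |  |
| spring | 1.50 M | 0.750 M |  |
| summer | 0.170 M | 1.50 M | 10 h |

| run | time / h | [Xp] / M |
|---|---|---|
| dawn run | 1.4 | 0.178 |
| dawn run | 2.9 | 0.228 |
| dawn run | 4.3 | 0.231 |
| dawn run | 5.7 | 0.244 |
| dawn run | 7.1 | 0.248 |
| dawn run | 8.6 | 0.251 |
| dawn run | 10 | 0.250 |
| autumn run | 1.4 | 0.079 |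
| autumn run | 2.9 | 0.110 |
| autumn run | 4.3 | 0.121 |
| autumn run | 5.7 | 0.133 |
| autumn run | 7.1 | 0.132 |
| autumn run | 8.6 | 0.130 |
| autumn run | 10 | 0.140 |
| winter run | 1.4 | 0.226 |
| winter run | 2.9 | 0.267 |
| winter run | 4.3 | 0.284 |
| winter run | 5.7 | 0.299 |
| winter run | 7.1 | 0.297 |
| winter run | 8.6 | 0.297 |
| winter run | 10 | 0.315 |
| spring run | 1.4 | 0.320 |
| spring run | 2.9 | 0.366 |
| spring run | 4.3 | 0.391 |
| spring run | 5.7 | 0.412 |
| spring run | 7.1 | 0.412 |
| spring run | 8.6 | 0.413 |
| spring run | 10 | 0.409 |

(standard deviation of a reading: 0.004 M)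

- the exponent of [Xa] in the starting rate at the charge of the dawn run (at the point where two percent of the Xa have become Xp) (one fixed amount of Xp, the same in the runs compared)
- the exponent of [Xb] in the starting rate at the charge of the dawn run (at the point where two percent of the Xa have become Xp)
- Xp in the summer run at 10 h, as a share of the Xa charged

- Overall: Xa + Xb -> Xp.
- Constant volume, constant temperature.
- "The second partner" is Xb.
- An order is taken over about fifteen percent of the charge, up and down.

The puzzle stands in the dawn run: Xp lies flat near 0.250 M from 7.1 h on, yet by the overall equation 0.250 M of Xa and 0.500 M of Xb remain unused. A plain equilibrium would hold [Xp]/([Xa][Xb]) steady on those leftovers, but it reads 2.00 /M at dawn and 1.10 /M in spring.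

My reckoning therefore takes the plateau as the end of Xa, the limiting reagent at dawn, with part of it leaving by a path that makes no Xp. With A the Xa charged, P the plateau and B the mean Xb, that is, the Xb charged less P/2, the balance of Xa reads:

w = (A − P)/P = g·(A/2)/B

Dawn has w = 1.00, so g = 2.50. This g is the loss number, the Xa lost per Xp made when [Xa] equals [Xb]; the loss is taken to go as [Xa]/[Xb], with A/2 as the mean [Xa]. As a reading it carries a spread: the last readings, taken likewise as the end of Xa, give 1.94 in spring, where Xb is the smaller charge, and 2.70 in autumn.

Taking summer as on its plateau at 10 h, with P close to A in the mean of Xb: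

w = 0.150, share of Xa as Xp = 1/(1 + w) = 86.9%

The first readings come late for starting rates: dawn at 1.4 h already stands at 71.2% of its last reading. I take an exponent of one for each partner, as the overall equation writes them.

The forecast differs, with 0.8 and 0.8 for the orders and 84% (76% to 90%) for summer, holding that “the reverse step behaves as second order in product”.

The flask gives orders of 1.0 and 1.0, and summer comes to 85.0%, 1.9 percentage points under my reckoning.

    Xa + Xb → Xp + Xh (1.001 /M/h)
    2 Xb → E (0.2005 /M/h)
    2 Xa → L (1.202 /M/h)

At the fixed amount of Xp, spring runs 3.1 times the dawn rate on 3.00 times the Xa. Dawn's g, put on the winter flask with the mean Xb taken from its readings from 7.1 h on, gives w = 0.659 and a share of 60.3%, and those winter readings average 60.6% of the Xa charged.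

All runs are calculated for substances that don't exist; the scatter is artificial.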